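All runs were computed with made-up constants; the scatter is artificial.

If the stall in the east flask was a balance and not dead reagent, taking target out had to pay too, so I let the next move hang on one quotient.

| setting | east | north | flask |
|---|---|---|---|
| starting material | 0.10 M | 0.10 M | 0.10 M |
| reagent | 0.050 M | 0.050 M | 0.0500 M |
| second substrate | 0.10 M | 0.10 M | 0.100 M |
| temperature | 0 °C | 6 °C | 0 °C |
| remark | the very flask that is asked about, followed so far | run made earlier |  |
| time |  |  | 12 min |

| run | time / min | target / % | starting material / % |
|---|---|---|---|
| east | 0.833 | 8.8 | 91.4 |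
| east | 2.00 | 14.6 | 85.9 |
| east | 4.00 | 18.6 | 81.3 |
| east | 10.0 | 22.4 | 77.3 |
| north | 0.833 | 11.5 | 88.0 |
| north | 2.00 | 16.6 | 82.8 |
| north | 4.00 | 19.7 | 79.8 |
| north | 10.0 | 21.1 | 78.5 |

(scatter of a reading: 0.3 percentage points)
- red: at 12 min raise the temperature by 15 K, then wait 4.0 min
- blue: at 12 min take out 90% of the target then present, then wait 4.0 min
- ochre: change nothing and wait 4.0 min more
- teal: at 12 min add reagent, 100% of the amount charged, then wait 4.0 min
- target that was removed still counts
- the numbers in the tables scatter by 0.3 percentage points (one standard deviation)
- additions bring no volume worth counting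
1. target, in percent of the starting material first charged, at 12 min
2. which option adds most target ("none" when 2 percentage points or less is all one gets) (red / blue / ochre / teal / none)
3. target present, with what was taken out counted in, in percent of the starting material first charged, after blue
4. target present, with what was taken out counted in, in percent of the starting material first charged, after ochre

1. I read the east run first. Target reached 22.4% at 10.0 min, although the reagent charge, the limiting reagent, allowed 50.0%. Target plus starting material stayed near 100%, so I wrote P for target, A for starting material and R for charged reagent minus target, in M.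

2. That last east reading gave Q = P/(A·R) = 10.5 L mol⁻¹. I called this the stall quotient, target over starting material times reagent not held in target, an apparent equilibrium constant. The warmer north run gave 9.30 L mol⁻¹, lower than the east value, so I expected red to lose target.

3. Holding Q fixed, totals a and b of starting material and reagent give a closed estimate of the level of target x, which I called the ceiling: Q(a−x)(b−x) = x, so x = (s − sqrt(s·s − 4ab))/2, with s = a + b + 1/Q.

4. Teal doubled b, and the ceiling came to 39.0%. Blue left a = 0.0798 M and b = 0.0298 M, and with the removed target counted in, the ceiling came to 32.5%, lower than teal's. These were estimates at fixed Q, and 4.0 min might not reach them. I chose teal, expected ochre to add less than 2 percentage points, and put target at 12 min above that last reading.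

5. The forecast gave 22.9%, teal, 23.6% for blue and 23.6% for ochre, holding that “the reaction is not equilibrium-limited”. On blue it stood below my ceiling.

6. The east flask gave 22.9% at 12 min, teal added 15 points, blue reached 28.7%, and ochre reached 23.4%.

    starting material + reagent ⇌ target (K = 27.0 L mol⁻¹, k = 0.0490 L mol⁻¹ s⁻¹, Ea = 57.0 kJ mol⁻¹, ΔH = −21.0 kJ mol⁻¹)
    second substrate + reagent ⇌ second product (K = 1.60 L mol⁻¹, k = 0.0230 L mol⁻¹ s⁻¹, Ea = 39.0 kJ mol⁻¹, ΔH = −26.0 kJ mol⁻¹)
    reagent ⇌ dormant form (K = 1.10, k = 0.00430 s⁻¹, Ea = 74.0 kJ mol⁻¹, ΔH = 10.0 kJ mol⁻¹)
    (constants at 0 °C)

That blue value lies above the forecast and below my ceiling. At 12.0 min the east flask still held 23.5% of its reagent free, with dormant form at 0.0135 M. Its own Q at that time was 11.0 L mol⁻¹. With 10.5 L mol⁻¹, the neighbour charged with 0.020 M of reagent has an estimated ceiling of 9.73%, and that neighbour stood at 9.86% at 12.0 min.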